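**Retrosynthetic overview**

1. The cyclobutane carries its four heteroatoms all-trans (O, O, Br, Br alternate up and down); each ring bromine is cis to the vinylic C–Br carbon of the neighbouring butenolide, so it must be installed together with that ring. Ring order: cyclobutane (bought as 2-hydroxycyclobutanone) → butenolide B (R side chain) → butenolide A (S side chain).
2. Last disconnection: ring A by anti bromolactonisation (O–C(spiro) bond and ring C–Br bond trans) of a cyclobutenyl bromodienoate, itself made from a spiro cyclobutanone and the (S)-dibromoacrylate by Br/Mg exchange, 1,2-addition and dehydration.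
3. Key disconnection: ring B by palladium-catalysed syn carbobromination. The vinylic C–Br bond of the (R)-3,3-dibromoacrylate ester adds across the enol-ester C=C of a cyclobutene, forming the C(vinyl)–C(spiro) bond and the ring C–Br bond on the same face.
4. Enabling feature: in ring B the spiro carbon (C5 of the butenolide) bears the lactone oxygen, and its cyclobutane neighbour bears bromine cis to the vinylic carbon C4. C4–C5 and C–Br are therefore syn across what was an enol-ester double bond of the four-membered ring.
5. Both acyl units come from one racemic Baylis–Hillman adduct (lipase resolution gives both antipodes; ozonolysis; dibromo-olefination). The absolute configuration of the core comes from (S)-2-hydroxycyclobutanone, relayed through a silyloxy stereocentre that is later oxidised away.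

Key step: step 13

Assumption: both lipase resolutions follow Kazlauskas' rule (the (R)-alcohol is acetylated faster); with the opposite preference, alcohol and acetate would exchange roles after one methanolysis.

**Route**

Step 1
Reactants: 1 butanal; 2 tert-butyl acrylate
Product: 3 rac-tert-butyl 3-hydroxy-2-methylidenehexanoate
Conditions: DABCO (1 equiv), 1,4-dioxane/H2O 1:1, rt
Reagents that add atoms: none
Why: Morita–Baylis–Hillman reaction, in which the amine–acrylate zwitterion adds to the aldehyde and the amine is expelled; the carbinol centre forms racemic and is resolved in step 2.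

Step 2
Reactants: 3 rac-tert-butyl 3-hydroxy-2-methylidenehexanoate
Product: 4 tert-butyl (3R)-3-acetoxy-2-methylidenehexanoate and 5 tert-butyl (3S)-3-hydroxy-2-methylidenehexanoate
Conditions: lipase PS (Burkholderia cepacia), vinyl acetate, hexane, rt, to half conversion; chromatography
Reagents that add atoms: vinyl acetate, C=COC(C)=O
Why: lipase-catalysed kinetic resolution by irreversible transesterification, which should acetylate the (R)-alcohol faster, so that both antipodes are obtained and both are carried on.

Step 3
Reactants: 5 tert-butyl (3S)-3-hydroxy-2-methylidenehexanoate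
Product: 6 tert-butyl (3S)-3-acetoxy-2-methylidenehexanoate
Conditions: Ac2O, Et3N, DMAP (cat.), CH2Cl2, 0 °C
Reagents that add atoms: acetic anhydride, CC(=O)OC(C)=O
Why: DMAP-catalysed O-acylation, in which no bond to the stereocentre is broken.

Step 4
Reactants: 4 tert-butyl (3R)-3-acetoxy-2-methylidenehexanoate
Product: 8 tert-butyl (3R)-3-acetoxy-2-oxohexanoate, via ozonide 7 (not isolated)
Conditions: O3, CH2Cl2, −78 °C; then Me2S, −78 °C to rt
Reagents that add atoms: ozone, [O-][O+]=O
Why: ozonolysis of the 1,1-disubstituted alkene with reductive work-up gives the α-keto ester under neutral conditions that should leave the α-acetoxy ketone stereocentre untouched.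

Step 5
Reactants: 6 tert-butyl (3S)-3-acetoxy-2-methylidenehexanoate
Product: 10 tert-butyl (3S)-3-acetoxy-2-oxohexanoate, via ozonide 9 (not isolated)
Conditions: O3, CH2Cl2, −78 °C; then Me2S, −78 °C to rt
Reagents that add atoms: ozone, [O-][O+]=O
Why: the same ozonolysis with reductive work-up as in step 4, applied to the antipode.

Step 6
Reactants: 8 tert-butyl (3R)-3-acetoxy-2-oxohexanoate
Product: 11 tert-butyl (3R)-3-acetoxy-2-(dibromomethylidene)hexanoate
Conditions: CBr4, PPh3, CH2Cl2, 0 °C
Reagents that add atoms: carbon tetrabromide, BrC(Br)(Br)Br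
Why: Ramirez dibromo-olefination (first stage of the Corey–Fuchs sequence), in which Ph3P=CBr2 olefinates the activated ketone carbonyl of an α-keto ester to give the 3,3-dibromoacrylate without touching the stereocentre.

Step 7
Reactants: 10 tert-butyl (3S)-3-acetoxy-2-oxohexanoate
Product: 12 tert-butyl (3S)-3-acetoxy-2-(dibromomethylidene)hexanoate
Conditions: CBr4, PPh3, CH2Cl2, 0 °C
Reagents that add atoms: carbon tetrabromide, BrC(Br)(Br)Br
Why: the same Ramirez dibromo-olefination as in step 6, applied to the antipode.

Step 8
Reactants: 11 tert-butyl (3R)-3-acetoxy-2-(dibromomethylidene)hexanoate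
Product: 13 (3R)-3-acetoxy-2-(dibromomethylidene)hexanoic acid
Conditions: CF3CO2H, CH2Cl2, 0 °C to rt
Reagents that add atoms: none
Why: acidolysis of the tert-butyl ester with loss of 2-methylpropene, to which the secondary acetate and the vinylic bromides are inert.

Step 9
Reactants: 13 (3R)-3-acetoxy-2-(dibromomethylidene)hexanoic acid
Product: 14 (3R)-3-acetoxy-2-(dibromomethylidene)hexanoyl chloride
Conditions: (COCl)2, DMF (cat.), CH2Cl2, 0 °C to rt
Reagents that add atoms: oxalyl chloride, O=C(Cl)C(Cl)=O
Why: acid chloride formation through the Vilsmeier reagent; the acid has no α-hydrogen, so neither a ketene nor an epimerisable position can arise.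

Step 10
Reactants: 15 rac-2-hydroxycyclobutanone
Product: 16 (2S)-2-hydroxycyclobutanone
Conditions: Candida antarctica lipase B, vinyl acetate, t-BuOMe, rt, to slightly beyond half conversion; chromatography
Reagents that add atoms: none
Why: lipase-catalysed kinetic resolution of a cyclic acyloin, in which the (R)-alcohol should be acetylated and the (S)-alcohol recovered; this centre later fixes the absolute configuration of the cyclobutane core.

Step 11
Reactants: 16 (2S)-2-hydroxycyclobutanone
Product: 17 (2S)-2-{[tert-butyl(dimethyl)silyl]oxy}cyclobutanone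
Conditions: t-BuMe2SiOTf, 2,6-lutidine, CH2Cl2, −78 °C
Reagents that add atoms: tert-butyldimethylsilyl trifluoromethanesulfonate, CC(C)(C)[Si](C)(C)OS(=O)(=O)C(F)(F)F
Why: O-silylation under cold, weakly basic conditions that should not enolise the α-hydroxy ketone.

Step 12
Reactants: 17 (2S)-2-{[tert-butyl(dimethyl)silyl]oxy}cyclobutanone; 14 (3R)-3-acetoxy-2-(dibromomethylidene)hexanoyl chloride
Product: 19 (4S)-4-{[tert-butyl(dimethyl)silyl]oxy}cyclobut-1-en-1-yl (3R)-3-acetoxy-2-(dibromomethylidene)hexanoate, via potassium enolate 18 (not isolated)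
Conditions: KN(SiMe3)2, THF, −78 °C; then 14, −78 °C to −20 °C
Reagents that add atoms: none
Why: kinetic deprotonation at the CH2 group remote from the silyloxy-bearing carbon, then O-acylation of the potassium enolate by the hindered, non-enolisable acid chloride, gives the enol ester without touching the silyloxy stereocentre.

Step 13
Reactants: 19 (4S)-4-{[tert-butyl(dimethyl)silyl]oxy}cyclobut-1-en-1-yl (3R)-3-acetoxy-2-(dibromomethylidene)hexanoate
Product: 20 (1R)-1-[(1S,3S,4S)-1,8-dibromo-3-{[tert-butyl(dimethyl)silyl]oxy}-6-oxo-5-oxaspiro[3.4]oct-7-en-7-yl]butyl acetate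
Conditions: Pd[P(t-Bu)3]2 (10 mol %), toluene, 40 °C, no base
Reagents that add atoms: none
Why: Proposed new method: zerovalent palladium inserts into the C–Br bond of the dibromomethylidene group that is cis to the ester (with the bulky phosphine, insertion into the other C–Br bond is reversible), the alkenylpalladium bromide adds syn across the enol-ester C=C of the cyclobutene, and C(sp3)–Br reductive elimination with retention returns the catalyst, so the vinylic C–Br bond is added across the alkene with full atom economy. The closest known reaction type is the palladium-catalysed intramolecular carbohalogenation of alkenes by aryl and alkenyl halides under bulky-phosphine catalysis, known for alkenes that lead to neopentyl-type alkylpalladium species but not for enol esters or for alkylpalladium species with β-hydrogens. Ring B closes in the 5-exo-trig mode by forming the bond from the vinylic CBr carbon to the oxygen-bearing alkene carbon, which becomes the spiro carbon. The spiro centre is controlled by the adjacent silyloxy-bearing stereocentre (carbopalladation on the alkene face anti to the silyloxy group); the CHBr centre is controlled by the mechanism, because syn insertion and retentive C–Br elimination place bromine cis to the new C–C bond, a relationship that an external bromine source should not reach once the vinylic bromide of the butenolide shields that face. The step needs C–Br reductive elimination to win over β-hydride elimination toward the ring CH2 group: no base is present, so hydride elimination is reversible and would have to create a more strained cyclobutene, and the low temperature keeps the silyloxycyclobutene from electrocyclic ring opening.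

Step 14
Reactants: 20 (1R)-1-[(1S,3S,4S)-1,8-dibromo-3-{[tert-butyl(dimethyl)silyl]oxy}-6-oxo-5-oxaspiro[3.4]oct-7-en-7-yl]butyl acetate
Product: 21 (1R)-1-[(1S,3S,4S)-1,8-dibromo-3-hydroxy-6-oxo-5-oxaspiro[3.4]oct-7-en-7-yl]butyl acetate
Conditions: HF·pyridine, THF, 0 °C to rt
Reagents that add atoms: none
Why: fluoride-induced cleavage of the silyl ether under acidic conditions, which avoid an alkoxide that could migrate onto the neighbouring lactone carbonyl.

Step 15
Reactants: 21 (1R)-1-[(1S,3S,4S)-1,8-dibromo-3-hydroxy-6-oxo-5-oxaspiro[3.4]oct-7-en-7-yl]butyl acetate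
Product: 22 (1R)-1-[(3S,4S)-3,8-dibromo-1,6-dioxo-5-oxaspiro[3.4]oct-7-en-7-yl]butyl acetate
Conditions: Dess–Martin periodinane, CH2Cl2, 0 °C to rt
Reagents that add atoms: none
Why: Dess–Martin oxidation of the secondary alcohol under neutral conditions, so that the β-bromo ketone should not lose HBr; the auxiliary carbinol stereocentre is erased here after it has done its work.

Step 16
Reactants: 12 tert-butyl (3S)-3-acetoxy-2-(dibromomethylidene)hexanoate; 22 (1R)-1-[(3S,4S)-3,8-dibromo-1,6-dioxo-5-oxaspiro[3.4]oct-7-en-7-yl]butyl acetate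
Product: 24 tert-butyl (2E,3S)-3-acetoxy-2-{bromo[(1R,3S,4S)-3,8-dibromo-1-hydroxy-7-[(1R)-1-acetoxybutyl]-6-oxo-5-oxaspiro[3.4]oct-7-en-1-yl]methylidene}hexanoate, via magnesium carbenoid 23 (not isolated)
Conditions: 12, i-PrMgCl·LiCl, THF, −78 °C; then 22, −78 °C; AcOH, −78 °C
Reagents that add atoms: none
Why: chelation-directed Br/Mg exchange at the bromine cis to the ester gives an α-bromoalkenylmagnesium reagent (as known for β-haloacrylates) that adds to the strained, very electrophilic cyclobutanone from the face opposite the vinylic bromide of ring B; the cold acid quench keeps the alkoxide from closing onto the tert-butyl ester, and the new carbinol centre is removed in step 17.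

Step 17
Reactants: 24 tertiary alcohol from step 16
Product: 25 tert-butyl (2E,3S)-3-acetoxy-2-{bromo[(3S,4S)-3,8-dibromo-7-[(1R)-1-acetoxybutyl]-6-oxo-5-oxaspiro[3.4]octa-1,7-dien-1-yl]methylidene}hexanoate
Conditions: Burgess reagent (MeO2C–N–SO2–NEt3 inner salt), THF, rt
Reagents that add atoms: none
Why: Burgess dehydration (syn elimination through the sulfamate ester) of the tertiary alcohol; only the ring CH2 group offers β-hydrogens, so the cyclobutene C=C forms in conjugation with the bromoacrylate.

Step 18
Reactants: 25 cyclobutenyl bromodienoate from step 17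
Product: 26 target, (5S,6S,11R,12R)-4,10,11,12-tetrabromo-3-[(1S)-1-acetoxybutyl]-9-[(1R)-1-acetoxybutyl]-1,7-dioxadispiro[4.0.4.2]dodeca-3,9-diene-2,8-dione
Conditions: N-bromosuccinimide, MeCN, −20 °C to 0 °C, dark
Reagents that add atoms: N-bromosuccinimide, O=C1CCC(=O)N1Br
Why: bromolactonisation of a tert-butyl ester (halolactonisation with loss of 2-methylpropene), in which the bromonium ion should form on the cyclobutene face anti to the allylic bromine and the ester carbonyl oxygen opens it anti at the tertiary allylic carbon in the 5-exo mode; this sets the second spiro centre (oxygen trans to the new bromine and to the first lactone oxygen) and the last CHBr centre (trans to its neighbour).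

**Compound list**

1 | butanal | CCCC=O | starting material
2 | tert-butyl acrylate | C=CC(=O)OC(C)(C)C | starting material
3 | rac-tert-butyl 3-hydroxy-2-methylidenehexanoate | CCCC(O)C(=C)C(=O)OC(C)(C)C | intermediate
4 | tert-butyl (3R)-3-acetoxy-2-methylidenehexanoate | CCC[C@@H](OC(C)=O)C(=C)C(=O)OC(C)(C)C | intermediate
5 | tert-butyl (3S)-3-hydroxy-2-methylidenehexanoate | CCC[C@H](O)C(=C)C(=O)OC(C)(C)C | intermediate
6 | tert-butyl (3S)-3-acetoxy-2-methylidenehexanoate | CCC[C@H](OC(C)=O)C(=C)C(=O)OC(C)(C)C | intermediate
7 | ozonide (1,2,4-trioxolane) of 4, epimers at the trioxolane carbon, not isolated | CCC[C@@H](OC(C)=O)C1(C(=O)OC(C)(C)C)OCOO1 | intermediate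
8 | tert-butyl (3R)-3-acetoxy-2-oxohexanoate | CCC[C@@H](OC(C)=O)C(=O)C(=O)OC(C)(C)C | intermediate
9 | ozonide (1,2,4-trioxolane) of 6, epimers at the trioxolane carbon, not isolated | CCC[C@H](OC(C)=O)C1(C(=O)OC(C)(C)C)OCOO1 | intermediate
10 | tert-butyl (3S)-3-acetoxy-2-oxohexanoate | CCC[C@H](OC(C)=O)C(=O)C(=O)OC(C)(C)C | intermediate
11 | tert-butyl (3R)-3-acetoxy-2-(dibromomethylidene)hexanoate | CCC[C@@H](OC(C)=O)C(=C(Br)Br)C(=O)OC(C)(C)C | intermediate
12 | tert-butyl (3S)-3-acetoxy-2-(dibromomethylidene)hexanoate | CCC[C@H](OC(C)=O)C(=C(Br)Br)C(=O)OC(C)(C)C | intermediate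
13 | (3R)-3-acetoxy-2-(dibromomethylidene)hexanoic acid | CCC[C@@H](OC(C)=O)C(=C(Br)Br)C(=O)O | intermediate
14 | (3R)-3-acetoxy-2-(dibromomethylidene)hexanoyl chloride | CCC[C@@H](OC(C)=O)C(=C(Br)Br)C(Cl)=O | intermediate
15 | rac-2-hydroxycyclobutanone | OC1CCC1=O | starting material
16 | (2S)-2-hydroxycyclobutanone | O[C@H]1CCC1=O | intermediate
17 | (2S)-2-{[tert-butyl(dimethyl)silyl]oxy}cyclobutanone | CC(C)(C)[Si](C)(C)O[C@H]1CCC1=O | intermediate
18 | potassium (4S)-4-{[tert-butyl(dimethyl)silyl]oxy}cyclobut-1-en-1-olate, not isolated | [K+].[O-]C1=CC[C@@H]1O[Si](C)(C)C(C)(C)C | intermediate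
19 | (4S)-4-{[tert-butyl(dimethyl)silyl]oxy}cyclobut-1-en-1-yl (3R)-3-acetoxy-2-(dibromomethylidene)hexanoate | CCC[C@@H](OC(C)=O)C(=C(Br)Br)C(=O)OC1=CC[C@@H]1O[Si](C)(C)C(C)(C)C | intermediate
20 | (1R)-1-[(1S,3S,4S)-1,8-dibromo-3-{[tert-butyl(dimethyl)silyl]oxy}-6-oxo-5-oxaspiro[3.4]oct-7-en-7-yl]butyl acetate (ring Br cis to the vinylic CBr carbon; lactone O cis to the silyloxy group) | CCC[C@@H](OC(C)=O)C1=C(Br)[C@@]2(OC1=O)[C@@H](Br)C[C@@H]2O[Si](C)(C)C(C)(C)C | intermediate
21 | (1R)-1-[(1S,3S,4S)-1,8-dibromo-3-hydroxy-6-oxo-5-oxaspiro[3.4]oct-7-en-7-yl]butyl acetate | CCC[C@@H](OC(C)=O)C1=C(Br)[C@@]2(OC1=O)[C@@H](Br)C[C@@H]2O | intermediate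
22 | (1R)-1-[(3S,4S)-3,8-dibromo-1,6-dioxo-5-oxaspiro[3.4]oct-7-en-7-yl]butyl acetate | CCC[C@@H](OC(C)=O)C1=C(Br)[C@@]2(OC1=O)[C@@H](Br)CC2=O | intermediate
23 | tert-butyl (2E,3S)-3-acetoxy-2-[bromo(chloromagnesio)methylidene]hexanoate (Mg cis to the ester), not isolated | CC(C)(C)OC(=O)/C([C@H](CCC)OC(C)=O)=C(\[Mg]Cl)Br | intermediate
24 | tert-butyl (2E,3S)-3-acetoxy-2-{bromo[(1R,3S,4S)-3,8-dibromo-1-hydroxy-7-[(1R)-1-acetoxybutyl]-6-oxo-5-oxaspiro[3.4]oct-7-en-1-yl]methylidene}hexanoate (OH cis to the vinylic carbon of ring B) | CCC[C@@H](OC(C)=O)C1=C(Br)[C@@]2(OC1=O)[C@@H](Br)C[C@]2(O)/C(Br)=C(\C(=O)OC(C)(C)C)[C@H](CCC)OC(C)=O | intermediate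
25 | tert-butyl (2E,3S)-3-acetoxy-2-{bromo[(3S,4S)-3,8-dibromo-7-[(1R)-1-acetoxybutyl]-6-oxo-5-oxaspiro[3.4]octa-1,7-dien-1-yl]methylidene}hexanoate | CCC[C@@H](OC(C)=O)C1=C(Br)[C@@]2(OC1=O)[C@@H](Br)C=C2/C(Br)=C(\C(=O)OC(C)(C)C)[C@H](CCC)OC(C)=O | intermediate
26 | (5S,6S,11R,12R)-4,10,11,12-tetrabromo-3-[(1S)-1-acetoxybutyl]-9-[(1R)-1-acetoxybutyl]-1,7-dioxadispiro[4.0.4.2]dodeca-3,9-diene-2,8-dione (CNP0266230.1) | CCC[C@H](OC(C)=O)C1=C(Br)[C@@]2(OC1=O)[C@@H](Br)[C@H](Br)[C@@]21OC(=O)C([C@@H](CCC)OC(C)=O)=C1Br | target

**Step count and risks**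

Total step count: 18. Longest linear sequence: 13 steps (1, 2, 4, 6, 8, 9, 12, 13, 14, 15, 16, 17, 18).

Steps most likely to fail:

1. Step 13 (proposed new method). What may go wrong: β-hydride elimination from the cyclobutylpalladium intermediate (a Heck-type exit, possibly with chain walking), C–Br reductive elimination too slow at the temperature the silyloxycyclobutene tolerates, or insertion of palladium into the wrong C–Br bond. The fallback uses known chemistry and an anti instead of a syn addition; it sets out from 17 and comes back at 20. Ketone 17 is converted into (4S)-4-{[tert-butyl(dimethyl)silyl]oxy}cyclobut-1-en-1-yl trifluoromethanesulfonate F1 (KN(SiMe3)2, PhNTf2, THF, −78 °C; kinetic enolisation away from the silyloxy carbon). Miyaura borylation (B2pin2, PdCl2(dppf), KOPh, 40 °C) gives tert-butyl(dimethyl){[(1S)-2-(4,4,5,5-tetramethyl-1,3,2-dioxaborolan-2-yl)cyclobut-2-en-1-yl]oxy}silane F2. Suzuki coupling of F2 with dibromide 11 at the C–Br bond cis to the ester (Pd(PPh3)4, K3PO4, THF/H2O, 40 °C) gives tert-butyl (2E,3R)-3-acetoxy-2-{bromo[(4S)-4-{[tert-butyl(dimethyl)silyl]oxy}cyclobut-1-en-1-yl]methylidene}hexanoate F3. Bromolactonisation of F3 with N-bromosuccinimide (bromonium ion anti to the ring silyloxy group, ester oxygen anti to bromine, loss of 2-methylpropene) should give 20, because anti addition of oxygen and bromine leaves bromine cis to the vinylic carbon just as the syn carbobromination does.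

2. Step 16. What may go wrong: closure of the magnesium alkoxide onto the tert-butyl ester before the quench (which would give the butenolide without the fourth bromine), or loss of HBr from the β-bromo ketone under the basic reagent. The fallback sets out from 22 and comes back at 26. Ketone 22 is brominated at its only enolisable carbon under acid (Br2, AcOH, cat. HBr) to give (1R)-1-[(2R,3R,4S)-2,3,8-tribromo-1,6-dioxo-5-oxaspiro[3.4]oct-7-en-7-yl]butyl acetate F4, in which the α-bromine should settle trans to its neighbour by enol equilibration. Magnesium carbenoid 23 is then added at −78 °C and the adduct is allowed to warm, so that the alkoxide closes onto the tert-butyl ester (butenolide annulation of a β-magnesioacrylate) and gives 26 directly. The second spiro centre is then set by carbonyl addition anti to the vinylic bromide of ring B instead of by bromolactonisation.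

3. Step 18. What may go wrong: bromonium formation on the wrong face, 6-endo closure, or ionisation of the allylic bromide before the ester participates. The fallback sets out from 25 and comes back at 26. Diene 25 is treated with N-bromosuccinimide in THF/H2O, so that water instead of the ester captures the bromonium ion at the tertiary carbon and gives tert-butyl (2E,3S)-3-acetoxy-2-{bromo[(1S,2R,3R,4S)-2,3,8-tribromo-1-hydroxy-7-[(1R)-1-acetoxybutyl]-6-oxo-5-oxaspiro[3.4]oct-7-en-1-yl]methylidene}hexanoate F5. CF3CO2H in CH2Cl2 then cleaves the tert-butyl ester and closes the hydroxy acid to 26. The oxygen is thus introduced in a separate intermolecular event, and a wrong isomer could be removed at the bromohydrin stage.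

Further compounds

F1 | step 13 | (4S)-4-{[tert-butyl(dimethyl)silyl]oxy}cyclobut-1-en-1-yl trifluoromethanesulfonate | CC(C)(C)[Si](C)(C)O[C@H]1CC=C1OS(=O)(=O)C(F)(F)F
F2 | step 13 | tert-butyl(dimethyl){[(1S)-2-(4,4,5,5-tetramethyl-1,3,2-dioxaborolan-2-yl)cyclobut-2-en-1-yl]oxy}silane | CC(C)(C)[Si](C)(C)O[C@H]1CC=C1B1OC(C)(C)C(C)(C)O1
F3 | step 13 | tert-butyl (2E,3R)-3-acetoxy-2-{bromo[(4S)-4-{[tert-butyl(dimethyl)silyl]oxy}cyclobut-1-en-1-yl]methylidene}hexanoate | CC(C)(C)OC(=O)/C([C@@H](CCC)OC(C)=O)=C(Br)\C1=CC[C@@H]1O[Si](C)(C)C(C)(C)C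
F4 | step 16 | (1R)-1-[(2R,3R,4S)-2,3,8-tribromo-1,6-dioxo-5-oxaspiro[3.4]oct-7-en-7-yl]butyl acetate | CCC[C@@H](OC(C)=O)C1=C(Br)[C@@]2(OC1=O)[C@@H](Br)[C@H](Br)C2=O
F5 | step 18 | tert-butyl (2E,3S)-3-acetoxy-2-{bromo[(1S,2R,3R,4S)-2,3,8-tribromo-1-hydroxy-7-[(1R)-1-acetoxybutyl]-6-oxo-5-oxaspiro[3.4]oct-7-en-1-yl]methylidene}hexanoate | CCC[C@@H](OC(C)=O)C1=C(Br)[C@@]2(OC1=O)[C@@H](Br)[C@H](Br)[C@]2(O)/C(Br)=C(\C(=O)OC(C)(C)C)[C@H](CCC)OC(C)=O
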